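**Retrosynthetic overview**

1. The C24 chain is cut into three cheap pieces: dec-9-enoic acid (1) and dec-9-en-1-ol (2), joined acyclically as diene ester 3 (the lactone C–O bond is made before any ring exists), and 2,5-dibromothiophene (4), whose four ring carbons become C11–C14 of the target.
2. Only ring-forming event: both alkenes of 3 are hydroborated (bis-borane 5) and stitched onto the two C–Br bonds of symmetric 4 by a double B-alkyl Suzuki–Miyaura cyclocoupling (through bromothienyl boranes 6 and 7), giving thiophenophane lactone 8.
3. Key disconnection: the C11–C14 tetramethylene of 24-tetracosanolide (9) ⇐ the 2,5-disubstituted thiophene of 8. Raney Ni reductive desulfurization destroys the aromatic ring, removes sulfur and leaves the saturated 25-membered lactone.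
4. No macrolactonization, no ring-closing metathesis, no protecting groups; three steps.

Assumption: the target has no stereocentre (it is achiral), so "single enantiomer" requires no stereocontrol; the SMILES is taken as drawn (24 carbons, 25-membered ring).

**Route**

Step 1
Reactants: 1 dec-9-enoic acid; 2 dec-9-en-1-ol
Product: 3 dec-9-en-1-yl dec-9-enoate
Conditions: DCC (1.1 equiv), DMAP (0.1 equiv), CH2Cl2, 0 °C → rt
Reagents that add atoms: none
Why: Steglich esterification of an unhindered acid with a primary alcohol is reliable, leaves both terminal alkenes untouched and creates no stereocentre.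

Step 2
Reactants: 3 dec-9-en-1-yl dec-9-enoate; 4 2,5-dibromothiophene
Product: 8 12-oxa-26-thiabicyclo[21.2.1]hexacosa-1(25),23-dien-11-one (thiophenophane lactone), via bis(9-BBN) adduct 5 (not isolated), via acyl-arm bromothienyl borane 6 (not isolated), via alkoxy-arm bromothienyl borane 7 (not isolated)
Conditions: 9-BBN-H (2.2 equiv), THF, 0 °C → rt; then the solution of 5 and 4 (1.0 equiv) added by syringe pump over 20 h to PdCl2(dppf) (10 mol %), AsPh3 (10 mol %), Cs2CO3 (5 equiv), DMF/THF/H2O, 40 °C, final concentration 1 mM
Reagents that add atoms: none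
Why: Proposed new method: anti-Markovnikov hydroboration of both terminal alkenes with 9-BBN-H (the ester is inert at rt) gives 5; oxidative addition of zerovalent palladium into one C–Br bond of 4, base-assisted transmetalation of either B-alkyl terminus and reductive elimination give 6 or 7, which carry the remaining C–Br bond and the remaining borane in the same molecule, so that under slow-addition dilution the second coupling is an intramolecular, strain-free large-ring closure that outruns oligomerization; the closest known reaction types are the intramolecular B-alkyl Suzuki–Miyaura macrocyclization and the Kumada cyclocoupling of α,ω-di-Grignard reagents with dihaloarenes to [n]cyclophanes; no stereocentre is created.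

Step 3
Reactants: 8 12-oxa-26-thiabicyclo[21.2.1]hexacosa-1(25),23-dien-11-one
Product: 9 24-tetracosanolide (oxacyclopentacosan-2-one)
Conditions: Raney Ni (W-2, washed neutral, large excess), H2 (1 atm), THF/EtOH, 60 °C
Reagents that add atoms: none
Why: Raney Ni reductive desulfurization (Mozingo-type hydrodesulfurization) of a 2,5-dialkylthiophene cleaves both C–S bonds and saturates the four ring carbons to (CH2)4, while a lactone is inert to neutral Raney Ni/H2; no stereocentre is created.

**Compound list**

1 | dec-9-enoic acid | C=CCCCCCCCC(=O)O | starting material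
2 | dec-9-en-1-ol | C=CCCCCCCCCO | starting material
3 | dec-9-en-1-yl dec-9-enoate | C=CCCCCCCCC(=O)OCCCCCCCCC=C | intermediate
4 | 2,5-dibromothiophene (bulk bromination product of thiophene) | Brc1ccc(Br)s1 | starting material
5 | 10-(9-borabicyclo[3.3.1]nonan-9-yl)decyl 10-(9-borabicyclo[3.3.1]nonan-9-yl)decanoate | O=C(CCCCCCCCCB1C2CCCC1CCC2)OCCCCCCCCCCB1C2CCCC1CCC2 | intermediate (not isolated)
6 | 10-(9-borabicyclo[3.3.1]nonan-9-yl)decyl 10-(5-bromothiophen-2-yl)decanoate | O=C(CCCCCCCCCc1ccc(Br)s1)OCCCCCCCCCCB1C2CCCC1CCC2 | intermediate (not isolated)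
7 | 10-(5-bromothiophen-2-yl)decyl 10-(9-borabicyclo[3.3.1]nonan-9-yl)decanoate | O=C(CCCCCCCCCB1C2CCCC1CCC2)OCCCCCCCCCCc1ccc(Br)s1 | intermediate (not isolated)
8 | 12-oxa-26-thiabicyclo[21.2.1]hexacosa-1(25),23-dien-11-one: thiophene bridged from C2 to C5 by –(CH2)9–C(=O)–O–(CH2)10– | O=C1CCCCCCCCCc2ccc(CCCCCCCCCCO1)s2 | intermediate
9 | 24-tetracosanolide (oxacyclopentacosan-2-one), achiral | O=C1CCCCCCCCCCCCCCCCCCCCCCCO1 | target

**Totals and risk**

Total step count: 3. Longest linear sequence: 3 (1/2 → 3 → 8 → 9).

Steps most likely to fail, most risky first: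

Step 2 (bimolecular cyclocoupling; risk of linear and cyclic oligomers or reduced chain ends). Fallback: the two C–C bonds are made one at a time so that ring closure is strictly intramolecular. It sets out from 2 and 4. Alcohol 2 is treated with 9-BBN-H (2.1 equiv; the first equivalent borylates the hydroxyl with loss of H2) to give 9-{[10-(9-borabicyclo[3.3.1]nonan-9-yl)decyl]oxy}-9-borabicyclo[3.3.1]nonane F1 (not isolated). F1 is coupled with a threefold excess of 4 (PdCl2(dppf), Cs2CO3, DMF/THF/H2O) to give, after aqueous work-up, 10-(5-bromothiophen-2-yl)decan-1-ol F2. F2 is esterified with 1 (DCC, DMAP) to 10-(5-bromothiophen-2-yl)decyl dec-9-enoate F3. Hydroboration of F3 with 9-BBN-H (1.1 equiv) gives 7, where the fallback rejoins the route, and 7 closes to 8 by the well-precedented intramolecular B-alkyl Suzuki–Miyaura macrocyclization under syringe-pump dilution.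

Step 3 (Raney Ni; risk of incomplete desulfurization, olefinic by-products or ethanolysis of the lactone on basic nickel). Fallback: dearomatization and C–S cleavage are separated. It sets out from 8. Ionic hydrogenation (Et3SiH, CF3CO2H, 50 °C) saturates the thiophene to the thiolane 12-oxa-26-thiabicyclo[21.2.1]hexacosan-11-one F4 (cis/trans mixture, inconsequential because both stereocentres vanish in the next operation). The resulting ordinary dialkyl sulfide is then desulfurized under mild conditions with nickel boride Ni2B made in the flask from NiCl2·6H2O and NaBH4 (THF/MeOH, 0 °C), coming back to the route at 9.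

Step 1 (low risk; N-acylurea formation or difficult removal of the urea). Fallback: the ester is made through the alkyl C–O bond instead of the acyl C–O bond. It sets out from 2, which with MsCl and Et3N (CH2Cl2, 0 °C) gives dec-9-en-1-yl methanesulfonate F5. F5 alkylates the caesium carboxylate of 1 (Cs2CO3, DMF, 50 °C, SN2), coming back to the route at 3.

**Further compounds**

F1 | step 2 | 9-{[10-(9-borabicyclo[3.3.1]nonan-9-yl)decyl]oxy}-9-borabicyclo[3.3.1]nonane | B1(OCCCCCCCCCCB2C3CCCC2CCC3)C4CCCC1CCC4
F2 | step 2 | 10-(5-bromothiophen-2-yl)decan-1-ol | OCCCCCCCCCCc1ccc(Br)s1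
F3 | step 2 | 10-(5-bromothiophen-2-yl)decyl dec-9-enoate | C=CCCCCCCCC(=O)OCCCCCCCCCCc1ccc(Br)s1
F4 | step 3 | 12-oxa-26-thiabicyclo[21.2.1]hexacosan-11-one (cis/trans mixture) | O=C1CCCCCCCCCC2CCC(CCCCCCCCCCO1)S2
F5 | step 1 | dec-9-en-1-yl methanesulfonate | C=CCCCCCCCCOS(C)(=O)=O
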